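The numbers in the tables were computed from invented constants.

**Drying or not.** The amounts were 2.0 M of starting material and 0.600 M of capture agent, with protic impurity set from 0.0250 M in elm to 0.150 M in cedar. I had to choose whether to dry the next charge, and drying was worth it if free target at 15 min followed the impurity.

| flask | starting material | capture agent | protic impurity | remark | time |
|---|---|---|---|---|---|
| south-east | 2 M | 0.60 M | 0.021 M | run made earlier |  |
| north | 2 M | 0.60 M | 0.067 M | run made earlier |  |
| west | 2 M | 0.60 M | 0.18 M | run made earlier |  |
| elm | 2.0 M | 0.600 M | 0.0250 M |  | 15 min |
| larch | 2.0 M | 0.600 M | 0.0400 M |  | 15 min |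
| ash | 2.0 M | 0.600 M | 0.0600 M |  | 15 min |
| maple | 2.0 M | 0.600 M | 0.100 M |  | 15 min |
| cedar | 2.0 M | 0.600 M | 0.150 M |  | 15 min |

- south-east (time / min: target / %, starting material / %): 1.00: 0.7, 85.0; 2.50: 1.5, 69.9; 5.00: 3.7, 52.2; 8.00: 6.7, 38.0; 10.0: 9.1, 30.7
- north (time / min: target / %, starting material / %): 2.00: 1.6, 72.9; 4.00: 3.0, 57.0; 6.00: 4.7, 46.2; 8.00: 7.1, 37.5; 10.0: 8.4, 29.9
- west (time / min: target / %, starting material / %): 0.833: 0.9, 80.3; 1.50: 0.7, 73.2; 3.00: 1.5, 60.5; 6.00: 4.6, 43.2; 10.0: 7.9, 28.6

(each reading ± 0.3 percentage points)

- what was read earlier has a scatter of 0.3 percentage points, one standard deviation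
- a reading or a percentage of target counts all its forms, free or not
- the concentration of target that is asked is that of its free form alone
- "hardly changes" means that all values lie within two and a half points (for a concentration: within two and a half percent of the largest)
- a reading of starting material is of its free form alone

- [target] (only what is free in solution) at the end for elm, larch, ash, maple, cedar, in this order
- how that number moves from the first to the last of them (hardly changes / falls, then rises / rises, then falls / rises all the way / falls all the way)

**Half-lives counted.** The south-east run fell from 69.9% at 2.50 min to 30.7% at 10.0 min, so its readings halve in 6.32 min, my working half-life of free starting material, an apparent first-order half-life. The west run, holding 0.18 M of impurity against 0.021 M, read 6.48 min, so I carried one figure for both. The time allowed is 2.37 half-lives, which by my own reckoning leaves 0.355 M of free starting material in elm. I chose to leave the impurity undried.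

**The forecast.** The forecast gave 0.005 M of free target in elm and 0.005 M in cedar, shape hardly changes, reasoning that “if binding is tight, free target stays near zero in all five runs”. My count named starting material, not target, so we shared a direction and no number.

**The flask.** Free target came to 0.0455 M in elm and 0.0448 M in cedar, hardly changes.

    intermediate B ⇌ target (K = 0.450, k = 0.0310 min⁻¹)
    starting material + protic impurity → quenched substrate (k = 7.70 M⁻¹ min⁻¹)
    starting material → target (k = 0.00820 min⁻¹)
    starting material ⇌ intermediate A (K = 1.20, k = 0.140 min⁻¹)
    capture agent + intermediate A → trapped intermediate (k = 0.0270 M⁻¹ min⁻¹)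
    starting material + target ⇌ idle adduct, settled at all times (K = 15.0 M⁻¹)
    intermediate A → intermediate B (k = 0.170 min⁻¹)

**Idle adduct.** Part of what held free target in elm down to 0.0455 M is the tying up of starting material + target as idle adduct, together with the shortness of the time allowed: without the tying up elm gave 0.223 M, and by 150 min it gave 0.516 M. My half-life of 6.32 min put 0.355 M of starting material beside target, a free share of 15.8%, so the 0.289 M counted as target in elm leaves 0.0458 M. In cedar the same share of its counted 13.5% gives 0.0427 M, and the flask stood at 0.0448 M.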